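**Strategy.** Everything rests on cutting the C1–C2 bond of the bornane (bornane numbering). This unfolds the bicycle into (R)-α-campholenic aldehyde bearing a 2-fluoro-4,6-bis(methoxymethoxy)benzoyl group on its vinylic carbon, in which aldehyde C2 and enone β-carbon C1 sit 1,5 to each other across C3–C4–C7. One SmI2 reduction joins these two electrophilic carbons, closing the second cyclopentane of the bicyclo[2.2.1]heptane and creating quaternary C1, the endo C2 carbinol and C6. The feature exploited is this C2/C1 pair held by the cyclopentene ring, together with the C6 aryl ketone, which later lets the C2 oxygen displace fluoride to close the oxepane ring.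

Key step: step 11

Remark: atom labels C1–C7 follow bornane numbering; (R)-α-campholenic aldehyde (the enantiomer derived from (1S,5S)-α-pinene) is taken as purchasable; stereocentres that are erased again before the key step (epoxide and carbinol carbons) are drawn for the expected major isomer or left open.

**Step 1**
Reactants: 1 (R)-α-campholenic aldehyde
Product: 2 (R)-4-(2,2-dimethoxyethyl)-1,5,5-trimethylcyclopent-1-ene
Conditions: HC(OMe)3, MeOH, p-TsOH·H2O (cat.), rt
Reagents that add atoms: trimethyl orthoformate COC(OC)OC; methanol CO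
Why: Acid-catalysed acetalisation (the orthoformate removes the water) masks the aldehyde for the oxidation, hydride and organometallic steps ahead, and the stereocentre is β to the carbonyl and cannot epimerise.

**Step 2**
Reactants: 2 (R)-4-(2,2-dimethoxyethyl)-1,5,5-trimethylcyclopent-1-ene
Product: 3 3-(2,2-dimethoxyethyl)-1,2,2-trimethyl-6-oxabicyclo[3.1.0]hexane (oxygen trans to the side chain)
Conditions: mCPBA, CH2Cl2, 0 °C
Reagents that add atoms: 3-chloroperoxybenzoic acid O=C(OO)c1cccc(Cl)c1
Why: Prilezhaev epoxidation of the electron-rich trisubstituted alkene should deliver oxygen mainly anti to the side chain, and both new stereocentres are erased in steps 4 and 5, so the facial ratio is immaterial.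

**Step 3**
Reactants: 3 epoxide
Product: 4 4-(2,2-dimethoxyethyl)-3,3-dimethyl-2-methylidenecyclopentan-1-ol (hydroxyl trans to the side chain)
Conditions: 2,2,6,6-tetramethylpiperidine, n-BuLi, Et2AlCl, toluene, 0 °C; then aq. potassium sodium tartrate
Reagents that add atoms: none
Why: Amide-base isomerisation of an epoxide to an allylic alcohol, in which the aluminium-bound amide removes a methyl hydrogen (the ring neighbour on that side is quaternary and methyl C–H is preferred over ring CH2), so an exocyclic methylene forms and the oxygen stays on the former vinylic CH with its epoxide configuration.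

**Step 4**
Reactants: 4 allylic alcohol
Product: 5 (S)-4-(2,2-dimethoxyethyl)-3,3-dimethyl-2-methylidenecyclopentan-1-one
Conditions: MnO2 (activated), CH2Cl2, rt
Reagents that add atoms: none
Why: Allylic alcohol oxidation with activated MnO2 under neutral conditions gives the α-methylene ketone, which is used at once to avoid dimerisation.

**Step 5**
Reactants: 5 α-methylene ketone
Product: 7 (R)-4-(2,2-dimethoxyethyl)-2,3,3-trimethylcyclopent-1-en-1-yl trifluoromethanesulfonate, via lithium enolate 6 (not isolated)
Conditions: LiBH(s-Bu)3, THF, −78 °C; then PhNTf2, −78 °C → rt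
Reagents that add atoms: N-phenylbis(trifluoromethanesulfonimide) O=S(=O)(N(c1ccccc1)S(=O)(=O)C(F)(F)F)C(F)(F)F
Why: Conjugate (1,4) hydride reduction of the s-cis enone with an unsubstituted β-carbon gives a single enolate regioisomer, with its double bond towards the methyl-bearing carbon, and O-triflation fixes it as the tetrasubstituted enol triflate without relying on regioselective deprotonation of a ketone.

**Step 6**
Reactants: 8 5-fluororesorcinol
Product: 10 2-fluoro-4,6-dihydroxybenzaldehyde, via aryl iminium chloride 9 (not isolated)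
Conditions: POCl3, DMF, MeCN, 0 °C → rt; then H2O, 50 °C
Reagents that add atoms: N,N-dimethylformamide CN(C)C=O; water O
Why: Vilsmeier–Haack formylation of a resorcinol occurs para to one hydroxyl and ortho to the other, i.e. next to fluorine (the position between the two hydroxyls is more crowded), and hydrolysis of the iminium salt releases the aldehyde.

**Step 7**
Reactants: 10 2-fluoro-4,6-dihydroxybenzaldehyde
Product: 11 2-fluoro-4,6-bis(methoxymethoxy)benzaldehyde
Conditions: NaH, MOMCl, DMF, 0 °C → rt
Reagents that add atoms: chloromethyl methyl ether COCCl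
Why: Double Williamson O-alkylation of the phenoxides, with NaH chosen so that the hydrogen-bonded hydroxyl ortho to the formyl group is alkylated as well.

**Step 8**
Reactants: 7 enol triflate; 11 2-fluoro-4,6-bis(methoxymethoxy)benzaldehyde
Product: 12 [(4R)-4-(2,2-dimethoxyethyl)-2,3,3-trimethylcyclopent-1-en-1-yl][2-fluoro-4,6-bis(methoxymethoxy)phenyl]methanol
Conditions: CrCl2, NiCl2 (cat.), DMF, rt
Reagents that add atoms: none
Why: Nozaki–Hiyama–Kishi coupling, in which zerovalent nickel inserts into the C–OTf bond and transmetalation gives an alkenyl species of trivalent chromium that adds only to the aldehyde and tolerates acetal, MOM ethers and aryl fluoride; the carbinol centre forms without control and is removed in step 9.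

**Step 9**
Reactants: 12 allylic benzylic alcohol
Product: 13 [(4R)-4-(2,2-dimethoxyethyl)-2,3,3-trimethylcyclopent-1-en-1-yl][2-fluoro-4,6-bis(methoxymethoxy)phenyl]methanone
Conditions: MnO2 (activated), CH2Cl2, rt
Reagents that add atoms: none
Why: MnO2 oxidation of an alcohol that is both allylic and benzylic gives the aryl enone under neutral conditions that spare the acetal and the MOM ethers.

**Step 10**
Reactants: 13 enone acetal
Product: 14 4-[2-fluoro-4,6-bis(methoxymethoxy)benzoyl]-α-campholenic aldehyde
Conditions: HCl (0.5 M aq.), THF, 0 °C → rt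
Reagents that add atoms: water O
Why: Acid-catalysed acetal hydrolysis is selective because the dimethyl acetal of an aliphatic aldehyde ionises far faster than an aryl MOM ether (a formaldehyde acetal), so brief exposure to dilute acid should free only the aldehyde.

**Step 11**
Reactants: 14 4-[2-fluoro-4,6-bis(methoxymethoxy)benzoyl]-α-campholenic aldehyde
Product: 16 6-endo-[2-fluoro-4,6-bis(methoxymethoxy)benzoyl]borneol, via samarium enolate 15 (not isolated)
Conditions: SmI2 (2.5 equiv), THF, −78 → −30 °C, slow addition of 14; then sat. aq. NH4Cl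
Reagents that add atoms: none
Why: Single-electron transfer from divalent samarium to the aryl enone (or to the aldehyde) gives a samarium-bound radical anion, and in either case the productive bond is C2–C1: the ketyl carbon C2 (or the β-radical C1) adds across the tether C3–C4–C7, a second electron turns the C6 radical into the enolate of trivalent samarium 15, and protonation on work-up should give 16. The closest known reaction type is the SmI2 ketyl–olefin (aldehyde–enone) reductive cyclisation, here used to form a quaternary carbon. The ring closed is the second cyclopentane of the bicyclo[2.2.1]heptane (C1–C2–C3–C4–C7), formed in a 5-exo-trig mode with C6 outside the new ring. C1 is dictated by the C4 stereocentre, because the CH2CHO arm can reach only the face of the cyclopentene on which it stands; C2 should carry its oxygen endo, because only an endo oxygen is gauche to C6 and can share samarium with the aroyl oxygen, while the exo position is crowded by the syn C7 methyl; C6 is set when the enolate is protonated and, being α to the ketone, stays correctable in step 12. The selectivity needed is C–C bond formation at the β-carbon in place of pinacol coupling or simple reduction, and it is secured by geometry (coupling at the ketone carbon would leave the C1=C6 double bond at a bridgehead) and by withholding any proton source until the quench, which keeps the new ketone masked as its enolate.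

**Step 12**
Reactants: 16 6-endo-[2-fluoro-4,6-bis(methoxymethoxy)benzoyl]borneol
Product: 17 bornane-fused 6,8-bis(methoxymethoxy)-2,3,4,5-tetrahydro-1-benzoxepin-5-one
Conditions: KN(SiMe3)2 (1.3 equiv), THF, 0 → 60 °C
Reagents that add atoms: none
Why: Intramolecular SNAr (addition–elimination) of the endo C2 alkoxide on the fluorine-bearing carbon ortho to the activating ketone closes the seven-membered ring, and because C6–H is enolisable under these conditions any 6-exo epimer or lactol form of 16 is funnelled through the only isomer able to cyclise, leaving C6 endo.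

**Step 13**
Reactants: 17 benzoxepinone
Product: 19 bornane-fused 6,8-bis(methoxymethoxy)-2,3,4,5-tetrahydro-1-benzoxepine, via hydrazone 18 (not isolated)
Conditions: N2H4·H2O, KOH, diethylene glycol, 130 → 200 °C
Reagents that add atoms: none
Why: Wolff–Kishner reduction converts the ketone through its hydrazone into the benzylic CH2 with loss of N2 under hot KOH, conditions to which MOM and alkyl aryl ethers are inert, and the cis (endo,endo) ring fusion cannot change.

**Step 14**
Reactants: 19 bis-MOM benzoxepine; 20 N-methoxy-N-methyl-3-methylbutanamide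
Product: 22 7-(3-methylbutanoyl) derivative of 19, via aryllithium 21 (not isolated)
Conditions: n-BuLi, THF, 0 °C; then 20, −78 °C → rt; H2O
Reagents that add atoms: none
Why: Directed ortho-metalation takes place at the aryl C–H flanked by the two chelating MOM ethers, and the aryllithium is acylated by the Weinreb amide, whose chelated tetrahedral adduct prevents over-addition.

**Step 15**
Reactants: 22 acylated bis-MOM ether
Product: 23 6,8-dihydroxy-7-(3-methylbutanoyl) benzoxepine (free diphenol)
Conditions: HCl (3 M aq.), MeOH, 50 °C
Reagents that add atoms: none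
Why: Acid-catalysed acetal exchange in methanol removes both MOM groups, while the sec-alkyl aryl ether and the aryl ketone are stable.

**Step 16**
Reactants: 23 diphenol
Product: 25 target CNP0246493.1 (9-formyl derivative of 23), via chloro ether 24 (not isolated)
Conditions: Cl2CHOMe, TiCl4, CH2Cl2, −78 → 0 °C; then 1 M HCl (aq.)
Reagents that add atoms: dichloromethyl methyl ether COC(Cl)Cl; water O
Why: Rieche formylation, in which the TiCl4-activated dichloromethyl methyl ether attacks the single free position of the electron-rich ring, ortho to a titanium-bound phenoxide, and aqueous work-up hydrolyses the chloro ether to the aldehyde.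

**Compound list**

1 | (R)-α-campholenic aldehyde, 2-[(1R)-2,2,3-trimethylcyclopent-3-en-1-yl]acetaldehyde | O=CC[C@H]1CC=C(C)C1(C)C | starting material
2 | (R)-4-(2,2-dimethoxyethyl)-1,5,5-trimethylcyclopent-1-ene (dimethyl acetal of 1) | COC(OC)C[C@H]1CC=C(C)C1(C)C | intermediate
3 | 3-(2,2-dimethoxyethyl)-1,2,2-trimethyl-6-oxabicyclo[3.1.0]hexane, epoxide oxygen trans to the side chain | COC(OC)C[C@H]1C[C@@H]2O[C@]2(C)C1(C)C | intermediate
4 | 4-(2,2-dimethoxyethyl)-3,3-dimethyl-2-methylidenecyclopentan-1-ol, hydroxyl trans to the side chain | COC(OC)C[C@H]1C[C@H](O)C(=C)C1(C)C | intermediate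
5 | (S)-4-(2,2-dimethoxyethyl)-3,3-dimethyl-2-methylidenecyclopentan-1-one | COC(OC)C[C@H]1CC(=O)C(=C)C1(C)C | intermediate
6 | lithium (R)-4-(2,2-dimethoxyethyl)-2,3,3-trimethylcyclopent-1-en-1-olate | COC(OC)C[C@H]1CC(O[Li])=C(C)C1(C)C | intermediate
7 | (R)-4-(2,2-dimethoxyethyl)-2,3,3-trimethylcyclopent-1-en-1-yl trifluoromethanesulfonate | COC(OC)C[C@H]1CC(OS(=O)(=O)C(F)(F)F)=C(C)C1(C)C | intermediate
8 | 5-fluororesorcinol (5-fluorobenzene-1,3-diol) | Oc1cc(O)cc(F)c1 | starting material
9 | N-(2-fluoro-4,6-dihydroxybenzylidene)-N-methylmethanaminium chloride | C[N+](C)=Cc1c(O)cc(O)cc1F.[Cl-] | intermediate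
10 | 2-fluoro-4,6-dihydroxybenzaldehyde | O=Cc1c(O)cc(O)cc1F | intermediate
11 | 2-fluoro-4,6-bis(methoxymethoxy)benzaldehyde | O=Cc1c(F)cc(OCOC)cc1OCOC | intermediate
12 | [(4R)-4-(2,2-dimethoxyethyl)-2,3,3-trimethylcyclopent-1-en-1-yl][2-fluoro-4,6-bis(methoxymethoxy)phenyl]methanol, both carbinol epimers | COC(OC)C[C@H]1CC(C(O)c2c(F)cc(OCOC)cc2OCOC)=C(C)C1(C)C | intermediate
13 | [(4R)-4-(2,2-dimethoxyethyl)-2,3,3-trimethylcyclopent-1-en-1-yl][2-fluoro-4,6-bis(methoxymethoxy)phenyl]methanone | COC(OC)C[C@H]1CC(C(=O)c2c(F)cc(OCOC)cc2OCOC)=C(C)C1(C)C | intermediate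
14 | 4-[2-fluoro-4,6-bis(methoxymethoxy)benzoyl]-α-campholenic aldehyde, 2-[(1R)-4-aroyl-2,2,3-trimethylcyclopent-3-en-1-yl]acetaldehyde | O=CC[C@H]1CC(C(=O)c2c(F)cc(OCOC)cc2OCOC)=C(C)C1(C)C | intermediate
15 | bis(diiodosamarium) derivative of 16 (trivalent samarium): C2 alkoxide and C6 enolate | COCOc1cc(OCOC)cc(F)c1C(O[Sm](I)I)=C1C[C@@H]2C[C@H](O[Sm](I)I)[C@@]1(C)C2(C)C | intermediate
16 | 6-endo-[2-fluoro-4,6-bis(methoxymethoxy)benzoyl]borneol, (1R,2S,4R,6R) in bornane numbering | COCOc1cc(OCOC)cc(F)c1C(=O)[C@@H]1C[C@@H]2C[C@H](O)[C@@]1(C)C2(C)C | intermediate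
17 | bornane-fused 6,8-bis(methoxymethoxy)-2,3,4,5-tetrahydro-1-benzoxepin-5-one; benzoxepine locants O1, C2 = bornane C2, C3 = bornane C1, C4 = bornane C6, C5 = carbonyl carbon; O1 and C5 both endo; (1R,2S,4R,6R) in bornane numbering | COCOc1cc(OCOC)cc3c1C(=O)[C@@H]1C[C@@H]2C[C@H](O3)[C@@]1(C)C2(C)C | intermediate
18 | hydrazone of 17 | COCOc1cc(OCOC)cc3c1C(=NN)[C@@H]1C[C@@H]2C[C@H](O3)[C@@]1(C)C2(C)C | intermediate
19 | bornane-fused 6,8-bis(methoxymethoxy)-2,3,4,5-tetrahydro-1-benzoxepine (C5 now CH2), (1R,2S,4R,6S) in bornane numbering | COCOc1cc(OCOC)cc3c1C[C@@H]1C[C@@H]2C[C@H](O3)[C@@]1(C)C2(C)C | intermediate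
20 | N-methoxy-N-methyl-3-methylbutanamide | CC(C)CC(=O)N(C)OC | starting material
21 | 7-lithio derivative of 19 (lithium between the two MOM ethers) | COCOc1c([Li])c(OCOC)cc3c1C[C@@H]1C[C@@H]2C[C@H](O3)[C@@]1(C)C2(C)C | intermediate
22 | 7-(3-methylbutanoyl) derivative of 19 | COCOc1c(C(=O)CC(C)C)c(OCOC)cc3c1C[C@@H]1C[C@@H]2C[C@H](O3)[C@@]1(C)C2(C)C | intermediate
23 | 6,8-dihydroxy-7-(3-methylbutanoyl) analogue of 19 (free diphenol) | Oc1c(C(=O)CC(C)C)c(O)cc3c1C[C@@H]1C[C@@H]2C[C@H](O3)[C@@]1(C)C2(C)C | intermediate
24 | 9-[chloro(methoxy)methyl] derivative of 23 | Oc1c(C(=O)CC(C)C)c(O)c(C(Cl)OC)c3c1C[C@@H]1C[C@@H]2C[C@H](O3)[C@@]1(C)C2(C)C | intermediate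
25 | CNP0246493.1: 9-formyl-6,8-dihydroxy-7-(3-methylbutanoyl) benzoxepine fused to bornane, (1R,2S,4R,6S) in bornane numbering | CC(C)CC(=O)c1c(O)c(C=O)c2c(c1O)C[C@@H]1C[C@@H]3C[C@H](O2)[C@@]1(C)C3(C)C | target

**Step count.** Total: 16 steps. Longest linear sequence: 14 steps (steps 1–5 and 8–16, from 1 to 25); the arene branch (steps 6–7) joins at step 8.

**Steps most likely to fail**

Step 11. Electron transfer may end in simple reduction of the enone or the aldehyde, or in poor control at C2, instead of ring closure. The fallback sets out from 14 and makes the same C1–C2 bond by a neutral radical chain. With Bu3SnH and AIBN in benzene at 80 °C under high dilution, the stannyl radical adds to the aldehyde oxygen, the O-stannyl ketyl cyclises 5-exo onto C1 and the C6 radical takes hydrogen from the stannane. This should give the tributylstannyl ether of 16 F1, which aqueous KF cleaves, and the route is rejoined at 16; any C6 epimer converges in step 12.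

Step 13. Hydrazone formation may stall at the hindered, electron-rich carbonyl flanked by two ortho oxygens. The fallback sets out from 17: LiAlH4 (THF, 0 °C) should give the benzylic alcohol F2, NaH, CS2 and MeI the S-methyl xanthate F3, and Bu3SnH with AIBN in toluene at 110 °C (Barton–McCombie deoxygenation) the methylene compound, which rejoins the route at 19.

Step 8. Oxidative addition of the tetrasubstituted triflate may be slow, or the alkenylchromium species may be protonated before it adds to the hindered, electron-rich aldehyde. The fallback sets out from 7: Me3SnSnMe3, Pd(PPh3)4 and LiCl (THF, 65 °C) should give the alkenyl(trimethyl)stannane F4, tin–lithium exchange with MeLi (THF, −78 → 0 °C) the alkenyllithium F5, and addition of this to aldehyde 11 at −78 °C rejoins the route at 12.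

**Further compounds**

F1 | step 11 | O-tributylstannyl ether of 16 | COCOc1cc(OCOC)cc(F)c1C(=O)[C@@H]1C[C@@H]2C[C@H](O[Sn](CCCC)(CCCC)CCCC)[C@@]1(C)C2(C)C
F2 | step 13 | C5 alcohol from 17 (carbinol epimers) | COCOc1cc(OCOC)cc3c1C(O)[C@@H]1C[C@@H]2C[C@H](O3)[C@@]1(C)C2(C)C
F3 | step 13 | O-(C5) S-methyl xanthate of F2 | COCOc1cc(OCOC)cc3c1C(OC(=S)SC)[C@@H]1C[C@@H]2C[C@H](O3)[C@@]1(C)C2(C)C
F4 | step 8 | [(4S)-4-(2,2-dimethoxyethyl)-2,3,3-trimethylcyclopent-1-en-1-yl]trimethylstannane | COC(OC)C[C@H]1CC([Sn](C)(C)C)=C(C)C1(C)C
F5 | step 8 | [(4R)-4-(2,2-dimethoxyethyl)-2,3,3-trimethylcyclopent-1-en-1-yl]lithium | COC(OC)C[C@H]1CC([Li])=C(C)C1(C)C
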